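**Retrosynthetic overview**
1. Target ⇐ global desilylation of its tetra-TBS ether (two phenols, two primary alcohols).
2. Oxolane ring (formed last) ⇐ 5-exo etherification of a C2-symmetric (1R,2R,3R,4R)-1,4-diaryl-2,3-bis(silyloxymethyl)butane-1,4-diol. One benzylic C–O bond closes (inversion, or trans-selective cation capture) while the other carbinol is kept, which gives the 2,5-cis/3,4-trans pattern.
3. That tetraol ⇐ hydride opening of a cis-fused, bis-endo 4,8-diaryl-3,7-dioxabicyclo[3.3.0]octane-2,6-dione; both lactone rings are sacrificial.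
4. Bislactone (both rings formed first, in one operation) ⇐ two-directional auxiliary-controlled anti-aldol of a succinyl bis(oxazolidinone) with two molecules of O-silyl syringaldehyde, then double lactonisation that expels both auxiliaries.
5. Starting materials: syringaldehyde, succinyl chloride, (R)-4-benzyl-1,3-oxazolidin-2-one.

Assumption: the SMILES is read as the (2R,3R,4R,5S)-oxolane (aryl at C2 cis to the C3 CH2OH, aryl at C5 trans to the C4 CH2OH), and both enantiomers of 4-benzyl-1,3-oxazolidin-2-one are taken as catalogue chemicals.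

Abbreviations: TBS = tert-butyldimethylsilyl; TMS = trimethylsilyl; Ar = 4-(TBS-oxy)-3,5-dimethoxyphenyl; Xc = (4R)-4-benzyl-2-oxo-1,3-oxazolidin-3-yl.

**Route**

Step 1
Reactants: 1 syringaldehyde (4-hydroxy-3,5-dimethoxybenzaldehyde)
Product: 2 4-(TBS-oxy)-3,5-dimethoxybenzaldehyde
Conditions: TBSCl, imidazole, DMF, rt
Reagents that add atoms: tert-butyldimethylsilyl chloride, CC(C)(C)[Si](C)(C)Cl
Why: Standard phenol O-silylation (Corey protocol); the aryl silyl ether survives the aldol, hydride and sulfonylation steps and is removed by fluoride at the end without touching benzylic ethers; no stereocentre is involved.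

Step 2
Reactants: 3 (R)-4-benzyl-1,3-oxazolidin-2-one (2 equiv); 4 succinyl chloride
Product: 6 1,4-bis[(4R)-4-benzyl-2-oxo-1,3-oxazolidin-3-yl]butane-1,4-dione, via lithium oxazolidinide 5 (not isolated)
Conditions: n-BuLi, THF, −78 °C; then 4 (0.5 equiv), −78 → 0 °C
Reagents that add atoms: none
Why: Standard N-acylation of a lithiated Evans oxazolidinone by an acid chloride, carried out at both ends of the C4 diacid; the auxiliary stereocentres are not touched.

Step 3 (key step)
Reactants: 6; 2 (2.5 equiv)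
Product: 11 (1S,4R,5S,8R)-4,8-bis(Ar)-3,7-dioxabicyclo[3.3.0]octane-2,6-dione, via mono-aldol silyl ether 7 (not isolated), via bis-aldol bis-silyl ether 8 (not isolated), via bis-aldol diol 9 (not isolated), via monolactone 10 (not isolated)
Conditions: MgCl2 (0.3 equiv), Et3N, TMSCl, EtOAc, rt; then 1 M HCl–THF, rt → 40 °C
Reagents that add atoms: none
Why: Proposed new method: the closest known reactions are the Evans MgCl2-catalysed, TMSCl-trapped anti-aldol of single N-acyloxazolidinones with aromatic aldehydes and the aldol–lactonisation of succinate imides to paraconic lactones; here the same soft enolisation is run at both α-carbons of 6 (6 → 7 → 8), each Mg-chelated Z-enolate being attacked through a boat transition state on the face away from its own benzyl group (alkylation-type face selection), which with the (R)-auxiliary sets the α-carbon S and the carbinol R, anti, at both ends; O-silylation blocks retro-aldol and early lactonisation so both C–C bonds form on the open chain, and on acidic desilylation each γ-hydroxyl attacks the distal imide carbonyl (5-exo-trig) and expels the auxiliary, so only the C2-symmetric (2S,3S) bis-adduct can close both cis-fused rings and 11 emerges as 1S,4R,5S,8R with both aryl groups endo.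

Step 4
Reactants: 11
Product: 12 (1R,2R,3R,4R)-1,4-bis(Ar)-2,3-bis(hydroxymethyl)butane-1,4-diol
Conditions: LiBH4, THF–MeOH, 0 °C → rt
Reagents that add atoms: none
Why: Hydride reduction of both lactones to diols; LiBH4 leaves aryl silyl ethers alone, no C–O bond at a benzylic carbon is broken and the former α-carbons are not enolised, so all four stereocentres are carried over (descriptors change only through CIP priorities).

Step 5
Reactants: 12
Product: 15 (2R,3R,4R,5S)-2,5-bis(Ar)-3,4-bis(TBS-oxymethyl)oxolane, via bis-silyl diol 13 (not isolated), via monomesylate 14 (not isolated)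
Conditions: TBSCl (2.1 equiv), Et3N, DMAP (cat.), CH2Cl2, 0 °C; then MsCl (1.2 equiv), −30 → 0 °C
Reagents that add atoms: tert-butyldimethylsilyl chloride, CC(C)(C)[Si](C)(C)Cl
Why: Primary-selective DMAP-catalysed silylation followed by mesylation and intramolecular Williamson-type 5-exo-tet etherification; the two benzylic carbinols are equivalent by C2 symmetry, the one that acts as nucleophile keeps its configuration (aryl cis to its neighbouring CH2OTBS) and the sulfonylated carbon is inverted by SN2 or, if it ionises, is closed trans to its neighbouring CH2OTBS under allylic-strain control, so both pathways give the same 5S centre.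

Step 6
Reactants: 15
Product: 16 [(2R,3R,4R,5S)-2,5-bis(4-hydroxy-3,5-dimethoxyphenyl)oxolane-3,4-diyl]dimethanol
Conditions: Bu4NF, AcOH, THF, 0 °C → rt
Reagents that add atoms: none
Why: Fluoride-mediated desilylation of the two aryl and two primary silyl ethers; the acetic acid buffer keeps the freed phenoxide from opening the benzylic ether through a quinone methide, so no stereocentre is disturbed.

**Compound list**

1 | syringaldehyde (4-hydroxy-3,5-dimethoxybenzaldehyde) | COc1cc(C=O)cc(OC)c1O | starting material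
2 | 4-(TBS-oxy)-3,5-dimethoxybenzaldehyde | COc1cc(C=O)cc(OC)c1O[Si](C)(C)C(C)(C)C | intermediate
3 | (R)-4-benzyl-1,3-oxazolidin-2-one | O=C1OC[C@@H](Cc2ccccc2)N1 | starting material
4 | succinyl chloride (butanedioyl dichloride) | O=C(Cl)CCC(Cl)=O | starting material
5 | lithium (R)-4-benzyl-2-oxo-1,3-oxazolidin-3-ide | [Li+].O=C1OC[C@@H](Cc2ccccc2)[N-]1 | intermediate
6 | 1,4-bis[(4R)-4-benzyl-2-oxo-1,3-oxazolidin-3-yl]butane-1,4-dione | O=C(CCC(=O)N1[C@H](Cc2ccccc2)COC1=O)N1[C@H](Cc2ccccc2)COC1=O | intermediate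
7 | (2S)-2-[(R)-Ar(trimethylsilyloxy)methyl]-1,4-bis(Xc)butane-1,4-dione | C[Si](C)(C)O[C@@H](c1cc(OC)c(O[Si](C)(C)C(C)(C)C)c(OC)c1)[C@@H](C(=O)N1[C@H](Cc2ccccc2)COC1=O)CC(=O)N1[C@H](Cc2ccccc2)COC1=O | intermediate
8 | (2S,3S)-2,3-bis[(R)-Ar(trimethylsilyloxy)methyl]-1,4-bis(Xc)butane-1,4-dione | C[Si](C)(C)O[C@@H](c1cc(OC)c(O[Si](C)(C)C(C)(C)C)c(OC)c1)[C@@H](C(=O)N1[C@H](Cc2ccccc2)COC1=O)[C@H](C(=O)N1[C@H](Cc2ccccc2)COC1=O)[C@@H](O[Si](C)(C)C)c1cc(OC)c(O[Si](C)(C)C(C)(C)C)c(OC)c1 | intermediate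
9 | (2S,3S)-2,3-bis[(R)-Ar(hydroxy)methyl]-1,4-bis(Xc)butane-1,4-dione | O[C@@H](c1cc(OC)c(O[Si](C)(C)C(C)(C)C)c(OC)c1)[C@@H](C(=O)N1[C@H](Cc2ccccc2)COC1=O)[C@H](C(=O)N1[C@H](Cc2ccccc2)COC1=O)[C@@H](O)c1cc(OC)c(O[Si](C)(C)C(C)(C)C)c(OC)c1 | intermediate
10 | (4R)-4-benzyl-3-({(2R,3S,4S)-2-Ar-4-[(R)-Ar(hydroxy)methyl]-5-oxooxolan-3-yl}carbonyl)-1,3-oxazolidin-2-one | O=C1O[C@@H](c2cc(OC)c(O[Si](C)(C)C(C)(C)C)c(OC)c2)[C@@H](C(=O)N2[C@H](Cc3ccccc3)COC2=O)[C@H]1[C@@H](O)c1cc(OC)c(O[Si](C)(C)C(C)(C)C)c(OC)c1 | intermediate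
11 | (1S,4R,5S,8R)-4,8-bis(Ar)-3,7-dioxabicyclo[3.3.0]octane-2,6-dione (cis-fused; each aryl endo, cis to the neighbouring lactone carbonyl carbon) | O=C1O[C@@H](c3cc(OC)c(O[Si](C)(C)C(C)(C)C)c(OC)c3)[C@H]2C(=O)O[C@@H](c3cc(OC)c(O[Si](C)(C)C(C)(C)C)c(OC)c3)[C@@H]12 | intermediate
12 | (1R,2R,3R,4R)-1,4-bis(Ar)-2,3-bis(hydroxymethyl)butane-1,4-diol | O[C@@H](c1cc(OC)c(O[Si](C)(C)C(C)(C)C)c(OC)c1)[C@@H](CO)[C@H](CO)[C@@H](O)c1cc(OC)c(O[Si](C)(C)C(C)(C)C)c(OC)c1 | intermediate
13 | (1R,2R,3R,4R)-1,4-bis(Ar)-2,3-bis(TBS-oxymethyl)butane-1,4-diol | O[C@@H](c1cc(OC)c(O[Si](C)(C)C(C)(C)C)c(OC)c1)[C@@H](CO[Si](C)(C)C(C)(C)C)[C@H](CO[Si](C)(C)C(C)(C)C)[C@@H](O)c1cc(OC)c(O[Si](C)(C)C(C)(C)C)c(OC)c1 | intermediate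
14 | (1R,2R,3R,4R)-1,4-bis(Ar)-4-hydroxy-2,3-bis(TBS-oxymethyl)butyl methanesulfonate | CS(=O)(=O)O[C@@H](c1cc(OC)c(O[Si](C)(C)C(C)(C)C)c(OC)c1)[C@@H](CO[Si](C)(C)C(C)(C)C)[C@H](CO[Si](C)(C)C(C)(C)C)[C@@H](O)c1cc(OC)c(O[Si](C)(C)C(C)(C)C)c(OC)c1 | intermediate
15 | (2R,3R,4R,5S)-2,5-bis(Ar)-3,4-bis(TBS-oxymethyl)oxolane | COc1cc([C@H]2O[C@@H](c3cc(OC)c(O[Si](C)(C)C(C)(C)C)c(OC)c3)[C@@H](CO[Si](C)(C)C(C)(C)C)[C@@H]2CO[Si](C)(C)C(C)(C)C)cc(OC)c1O[Si](C)(C)C(C)(C)C | intermediate
16 | [(2R,3R,4R,5S)-2,5-bis(4-hydroxy-3,5-dimethoxyphenyl)oxolane-3,4-diyl]dimethanol | COc1cc([C@H]2O[C@@H](c3cc(OC)c(O)c(OC)c3)[C@@H](CO)[C@@H]2CO)cc(OC)c1O | target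

**Step count and risks**

Total steps: 6. Longest linear sequence: 5 steps (1 → 2 → 11 → 12 → 15 → 16; the branch 3 → 6 → 11 is equally long).

Steps most likely to fail:

Step 3. The second aldol must occur on an enolate that already carries a branched, stereogenic α-substituent. It may stall at 7 or give the unlike adduct, which cannot close the second lactone. The resident centre's bias is uncertain; it is matched only if the neighbouring imide carbonyl stays bound to magnesium. Fallback, setting out from 2 and coming back at 11: the central C–C bond is made instead of the two aldol bonds. Roskamp homologation of 2 (ethyl diazoacetate, SnCl2 cat., CH2Cl2) gives ethyl 3-Ar-3-oxopropanoate F1. Noyori–Ikariya transfer hydrogenation (RuCl(p-cymene)[(R,R)-TsDPEN], HCO2H–Et3N) gives ethyl (3R)-3-Ar-3-hydroxypropanoate F2. Its Fráter–Seebach dianion (LiN(iPr)2, 2.2 equiv, THF, −78 °C) is coupled oxidatively with CuBr2, each half reacting anti to the aryl group of its own lithium chelate, to give diethyl (2S,3S)-2,3-bis[(R)-Ar(hydroxy)methyl]butanedioate F3. Catalytic TsOH in toluene then closes both lactones to 11.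

Step 5. Mesylation can overrun to the bis-mesylate, and a benzylic cation can be captured by a silyl ether oxygen or eliminate. Fallback, setting out from 13 (isolated after the silylation) and coming back at 16: the ring is closed through a p-quinone methide instead of a sulfonate. K2CO3 in MeOH removes only the two aryl silyl ethers to give (1R,2R,3R,4R)-1,4-bis(4-hydroxy-3,5-dimethoxyphenyl)-2,3-bis(TBS-oxymethyl)butane-1,4-diol F4. A trace of CF3CO2H in CH2Cl2 at −20 °C converts one p-hydroxybenzylic alcohol into the p-quinone methide, which the other benzylic hydroxyl traps (oxa-1,6-addition, trans to the neighbouring CH2OTBS, kinetic control) to give (2R,3R,4R,5S)-2,5-bis(4-hydroxy-3,5-dimethoxyphenyl)-3,4-bis(TBS-oxymethyl)oxolane F5. Bu4NF/AcOH then gives 16.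

Step 2. Succinyl chloride can react through its cyclic lactone-type form or lose HCl to ketene-derived material, which would cut the yield of the double acylation. Fallback, setting out from 3 and coming back at 6: the two acyl groups are introduced one at a time. The lithium salt 5 opens succinic anhydride to 4-[(4R)-4-benzyl-2-oxo-1,3-oxazolidin-3-yl]-4-oxobutanoic acid F6. PivCl/Et3N converts it into the mixed pivalic anhydride F7, which acylates a second equivalent of 3 in the presence of LiCl/Et3N to give 6.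

**Further compounds**

F1 | step 3 | ethyl 3-[4-(tert-butyldimethylsilyloxy)-3,5-dimethoxyphenyl]-3-oxopropanoate | CCOC(=O)CC(=O)c1cc(OC)c(O[Si](C)(C)C(C)(C)C)c(OC)c1
F2 | step 3 | ethyl (3R)-3-[4-(tert-butyldimethylsilyloxy)-3,5-dimethoxyphenyl]-3-hydroxypropanoate | CCOC(=O)C[C@@H](O)c1cc(OC)c(O[Si](C)(C)C(C)(C)C)c(OC)c1
F3 | step 3 | diethyl (2S,3S)-2,3-bis{(R)-[4-(tert-butyldimethylsilyloxy)-3,5-dimethoxyphenyl](hydroxy)methyl}butanedioate | O[C@@H](c1cc(OC)c(O[Si](C)(C)C(C)(C)C)c(OC)c1)[C@@H](C(=O)OCC)[C@H](C(=O)OCC)[C@@H](O)c1cc(OC)c(O[Si](C)(C)C(C)(C)C)c(OC)c1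
F4 | step 5 | (1R,2R,3R,4R)-1,4-bis(4-hydroxy-3,5-dimethoxyphenyl)-2,3-bis{[(tert-butyldimethylsilyl)oxy]methyl}butane-1,4-diol | O[C@@H](c1cc(OC)c(O)c(OC)c1)[C@@H](CO[Si](C)(C)C(C)(C)C)[C@H](CO[Si](C)(C)C(C)(C)C)[C@@H](O)c1cc(OC)c(O)c(OC)c1
F5 | step 5 | (2R,3R,4R,5S)-2,5-bis(4-hydroxy-3,5-dimethoxyphenyl)-3,4-bis{[(tert-butyldimethylsilyl)oxy]methyl}oxolane | COc1cc([C@H]2O[C@@H](c3cc(OC)c(O)c(OC)c3)[C@@H](CO[Si](C)(C)C(C)(C)C)[C@@H]2CO[Si](C)(C)C(C)(C)C)cc(OC)c1O
F6 | step 2 | 4-[(4R)-4-benzyl-2-oxo-1,3-oxazolidin-3-yl]-4-oxobutanoic acid | OC(=O)CCC(=O)N1[C@H](Cc2ccccc2)COC1=O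
F7 | step 2 | 4-[(4R)-4-benzyl-2-oxo-1,3-oxazolidin-3-yl]-4-oxobutanoic 2,2-dimethylpropanoic anhydride | CC(C)(C)C(=O)OC(=O)CCC(=O)N1[C@H](Cc2ccccc2)COC1=O
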